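The runs stem from a simulated flask from invented constants; scatter was added.

Read the end of Friday's run first. From 2.50 d on its readings move by little more than their scatter, and the sum of X over the sum of Z in those readings is the stall ratio, which reads 1.93: my reading of the balance Z and X reach when nothing pulls on them. Tuesday's Q climbs to 56.8 %, more than the half that was Z, so I read G as reaching Q through X, with the same ratio on its side.

| flask | Z | G | E | remark | time |
|---|---|---|---|---|---|
| Friday's | 38 mM | 38 mM | 1.2 equiv | run made earlier |  |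
| Saturday's | 38 mM | 38 mM | 1.9 equiv | run made earlier |  |
| Tuesday's | 19 mM | 19 mM | 2.5 equiv | run made earlier |  |
| flask | 38 mM | 38 mM | 2.50 equiv |  | 15 d |

| run | time / d | X / % | Q / % | Z / % |
|---|---|---|---|---|
| Friday's | 0.208 | 7.4 | 18.3 | 28.6 |
| Friday's | 0.500 | 15.2 | 24.4 | 18.0 |
| Friday's | 1.04 | 18.2 | 28.6 | 11.5 |
| Friday's | 2.50 | 21.4 | 33.2 | 9.0 |
| Friday's | 6.00 | 17.5 | 33.5 | 10.9 |
| Friday's | 15.0 | 19.1 | 32.6 | 10.2 |
| Saturday's | 0.208 | 8.9 | 26.4 | 20.5 |
| Saturday's | 0.500 | 11.5 | 34.7 | 10.9 |
| Saturday's | 1.04 | 13.4 | 40.7 | 5.9 |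
| Saturday's | 2.50 | 12.1 | 44.3 | 1.6 |
| Saturday's | 6.00 | 7.2 | 47.6 | 3.4 |
| Saturday's | 15.0 | 6.7 | 49.8 | 2.4 |
| Tuesday's | 0.208 | 8.2 | 21.7 | 26.2 |
| Tuesday's | 0.625 | 12.8 | 33.9 | 10.4 |
| Tuesday's | 1.67 | 14.5 | 41.4 | 4.9 |
| Tuesday's | 5.00 | 8.0 | 48.2 | 2.6 |
| Tuesday's | 15.0 | 0.1 | 56.8 | 0.1 |

(each reading ± 1 percentage point)

- the best time, 15 d at the latest, for X
- the amount of X, in percent of the Z and G together charged, at that time
- earliest time at which at least nineteen twentieths of that best amount are there, in d
- latest time at which they still are, in d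

- E is single-handed; Z and G are mirror images of each other, charged as a racemate, each of them at the stated concentration
- the handed part of E does not stay in what it makes, so the products of the two hands are mirror images too

Now run the flask slowly. In the first instants E eats Z: at 0.208 d Friday's Z reads 28.6 % and Saturday's, with more E, 20.5 %. In the middle Z and G thin out while X, fed by both, rises. As I read it, X takes no E and goes back to Z and G, so it tops where gain equals return:

X at its top = 1.93 / 2 × (Z + G)

At the end, Tuesday's run, with the same equivalents, reads X at 0.1 %, so I expect the flask's X to drain away as well.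

The flask holds twice the E concentration of Tuesday's run, which speeds up E's steps but not the step into X, so I commit to a top between 7.25 % and Tuesday's reading of 14.5 %. The forecast holds that “it should follow Tuesday's curve at half the time”, and gives 14.5 % at 0.8 d, from 0.43 d to 1.25 d.

The flask gives 10.3 % at 0.768 d, with the band asked about running from 0.500 d to 1.15 d. At the best time Z is 3.43 % and G 8.06 %, so the stall ratio puts X at 11.1 %.

    Z ⇌ X (K = 1.80, k = 0.0230 h⁻¹)
    E → D (k = 0.00220 h⁻¹)
    E + G → L (k = 1.70 M⁻¹ h⁻¹)
    G ⇌ X (K = 1.80, k = 0.0230 h⁻¹)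
    E + Z → Q (k = 2.80 M⁻¹ h⁻¹)

Take a second flask with 0.620 equiv of E, the limiting reagent. If each E takes one Z or G, 31.0 % is used and the rest splits by the stall ratio: X 33.9 %, Z 17.6 %. At 15.0 d that second flask holds X 33.0 %, Z 18.3 %, E 0 %.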